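**Reading time.** A reading of Thursday's closed flask at 40 h is worth trusting if its chains have stopped growing by then.

all flasks: initiator 0.50 mM
- Tuesday's: free monomer 10 mM; a single well-mixed tank run continuously and read at steady state, 40 h in it on average
- Monday's: free monomer 10 mM; one stirred flow tank at steady state, fed with the mixture as stated, mean residence time 120 h
- Friday's: free monomer 10 mM (fed, over 20.0 h); all but free monomer at the start; free monomer goes in evenly over 20.0 h, the run ends at 40 h; time 40 h
- Thursday's: free monomer 10 mM; everything together in a closed stirred flask, run for 40 h; time 40 h

    free monomer + initiator → living end + monomer in chains (k1 = 201 M⁻¹ h⁻¹)
    free monomer + living end → monomer in chains + living end, rate k2*[living end]*[free monomer] (k2 = 53.4 M⁻¹ h⁻¹)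
    monomer in chains + living end → free monomer + living end, rate k3*[living end] as long as [monomer in chains] is above zero (k3 = 0.0318 h⁻¹)
    free monomer ⇌ dormant form (K4 = 5.11, k4 = 0.0101 h⁻¹)
    living end + monomer in chains → dead end (k5 = 35.9 M⁻¹ h⁻¹)

- the stated concentrations are those of everything mixed, before any reaction; amounts are the same in each set-up
- the feed brings no volume worth counting
- run time (Friday's): 40 h

1. the set-up with the highest amount of monomer in chains at the outlet or at the end, in percent of the free monomer put in ("none" if the first two lie within 2 percentage points) (Tuesday's / Monday's / Friday's / Thursday's / none)
2. amount of monomer in chains at the outlet or at the end, in percent of the free monomer put in, Tuesday's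
3. amount of monomer in chains at the outlet or at the end, in percent of the free monomer put in, Monday's
4. amount of monomer in chains at the outlet or at the end, in percent of the free monomer put in, Friday's
5. amount of monomer in chains at the outlet or at the end, in percent of the free monomer put in, Thursday's

**Ends counted.** I bracket Thursday's flask by hand. Let p be monomer in chains and m free monomer, both as fractions of the charged free monomer, and let n be initiator on the same scale, 5.00%. Initiator goes in about 0.498 h, while the pseudo-first-order growth time at the charged ends is 37.5 h. Initiation is far quicker, so I take n ends as present from the start.

**The ceiling.** Each end adds to p in proportion to m and dies in proportion to p. The ends therefore cancel from the ratio, and so does time. Ends lost per unit of p gained are the death constant over the growth constant, times p/m. Summing this until n ends are spent gives the chain ceiling, the square root of 2 times growth constant over death constant times n times m. At m of one, the chain ceiling is 38.6%. That is my upper bound.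

**The floor.** Taking m at its dormant equilibrium share gives 15.6%. But the forward half-life to the dormant form is 68.6 h, longer than the run. So I take m as what the forward step leaves at 40 h, with a full ceiling of chains also removed: 41.0%. The floor rises to 24.7%.

**The forecast.** It names Thursday's as best, with 17.1% for Tuesday's, 15.2% for Monday's, 23.5% for Friday's and 26% for Thursday's: “The closed flask does best because it has high monomer while the ends are alive”. Its Thursday figure lies above my floor and below my ceiling.

**The result.** Tuesday's gives 17.1%, Monday's 15.2%, Friday's 23.7% and Thursday's 26.6%, the highest.

**Why it stops.** Thursday's chains stop at the ceiling's mechanism. Striking out the death of ends on chains lifts Thursday's yield from 26.6% to 53.7%. A run ten times as long barely moves it. Read through the ceiling, Thursday's 26.6% implies an m of 47.5%, a little above its end reading of 44.8%. Friday's highest free monomer, 7.40 mM, is 74.0% of the charge, so Friday's ceiling is 33.2%, and Friday's flask ends below it at 23.7%.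

All constants belong to no real substance, and the outcome is calculated.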